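Ring A is cut at C1=C10 and C4–C5 (halimane locants: C4 carries methyl and ester, C5/C10 are the ring fusion). The design exploits that the C18 carboxyl on C4 and the C15 oxygen of the C9 side chain lie on the same face of the ring A/ring B core: they are joined as a temporary ester. The precursor is a ring B alkenylstannane whose side chain ends in a (2E,4Z)-5-iodo-2-methyldienoate. One operation closes a 13-membered ring by sp2–sp2 coupling (C1–C10) and lets the tethered triene undergo disrotatory 6π-electrocyclisation (C4–C5), creating the C1=C10 olefin, quaternary C4 and C5. Methanolysis then frees the methyl ester and C15 alcohol.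

Key step: step 10

Remark: locants C1–C20 are the diterpene locants of the decalin (ring A = C1–C5, C10; ring B = C5–C10; side chain C11–C16 on C9; carboxyl carbon on C4 = C18); the target is the (4S,5R,8R,9S,13E) isomer, and 11 is taken as a catalogue chemical.

Step 1
Reactants: 1 2-methylcyclohex-2-en-1-one
Product: 3 (R)-[(2,3-dimethylcyclohex-1-en-1-yl)oxy]trimethylsilane, via aluminium enolate 2 (not isolated)
Conditions: Me3Al, Cu(O2CC4H3S) (copper thiophene-2-carboxylate, cat.), BINOL-derived phosphoramidite ligand (enantiomer that gives 3R), Et2O, −30 °C; then Me3SiOTf, −30 °C to 0 °C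
Reagents that add atoms: trimethylaluminium, C[Al](C)C; trimethylsilyl trifluoromethanesulfonate, C[Si](C)(C)OS(=O)(=O)C(F)(F)F
Why: Copper-catalysed asymmetric conjugate addition of methyl to the α-substituted enone should set C8 (R) under ligand control, and O-silylation of the aluminium enolate fixes the tetrasubstituted enolate regiochemistry for step 2.

Step 2
Reactants: 3 (R)-[(2,3-dimethylcyclohex-1-en-1-yl)oxy]trimethylsilane; 4 but-3-en-2-one
Product: 5 (2S,3R)-2,3-dimethyl-2-(3-oxobutyl)cyclohexan-1-one
Conditions: BF3·OEt2, i-PrOH, CH2Cl2, −78 °C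
Reagents that add atoms: none
Why: Mukaiyama–Michael addition builds the quaternary C9, the enone entering anti to the adjacent pseudoaxial C8 methyl so that the two methyl groups end cis (2S,3R).

Step 3
Reactants: 5 (2S,3R)-2,3-dimethyl-2-(3-oxobutyl)cyclohexan-1-one; 6 triethyl phosphonoacetate
Product: 7 ethyl (2E)-5-[(1S,2R)-1,2-dimethyl-6-oxocyclohexyl]-3-methylpent-2-enoate
Conditions: NaH, THF, 0 °C to 40 °C
Reagents that add atoms: none
Why: Horner–Wadsworth–Emmons olefination should occur only at the unhindered methyl ketone (the ring ketone is flanked by the quaternary carbon) and give mainly the E trisubstituted enoate, the minor Z isomer being removed by chromatography.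

Step 4
Reactants: 7 ethyl (2E)-5-[(1S,2R)-1,2-dimethyl-6-oxocyclohexyl]-3-methylpent-2-enoate
Product: 8 ethyl (2E)-5-[(1S,6R)-1,6-dimethyl-2-(trifluoromethylsulfonyloxy)cyclohex-2-en-1-yl]-3-methylpent-2-enoate
Conditions: Tf2O, 2,6-di-tert-butyl-4-methylpyridine, CH2Cl2, 0 °C to 23 °C
Reagents that add atoms: trifluoromethanesulfonic anhydride, O=S(=O)(OS(=O)(=O)C(F)(F)F)C(F)(F)F
Why: O-sulfonylation of the ketone under non-basic conditions gives the only possible enol triflate (C5=C10, since C9 is quaternary), while the electron-poor enoate olefin neither enolises nor attacks the activated carbonyl.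

Step 5
Reactants: 8 ethyl (2E)-5-[(1S,6R)-1,6-dimethyl-2-(trifluoromethylsulfonyloxy)cyclohex-2-en-1-yl]-3-methylpent-2-enoate
Product: 9 (5R,6S)-6-[(3E)-5-hydroxy-3-methylpent-3-en-1-yl]-5,6-dimethylcyclohex-1-en-1-yl trifluoromethanesulfonate
Conditions: i-Bu2AlH, CH2Cl2, −78 °C; aqueous potassium sodium tartrate
Reagents that add atoms: none
Why: 1,2-Reduction of the conjugated ester by the aluminium hydride gives the E allylic alcohol without touching the alkenyl triflate or the olefin geometry.

Step 6
Reactants: 9 (5R,6S)-6-[(3E)-5-hydroxy-3-methylpent-3-en-1-yl]-5,6-dimethylcyclohex-1-en-1-yl trifluoromethanesulfonate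
Product: 10 (2E)-5-[(1S,6R)-1,6-dimethyl-2-(trimethylstannyl)cyclohex-2-en-1-yl]-3-methylpent-2-en-1-ol
Conditions: Me3SnSnMe3, Pd(PPh3)4 (cat.), LiCl, THF, 65 °C
Reagents that add atoms: hexamethylditin, C[Sn](C)(C)[Sn](C)(C)C
Why: Palladium-catalysed stannylation of the alkenyl triflate (oxidative addition, Sn–Sn transmetalation, reductive elimination) installs the nucleophilic terminus at C10 and tolerates the free alcohol.

Step 7
Reactants: 10 (2E)-5-[(1S,6R)-1,6-dimethyl-2-(trimethylstannyl)cyclohex-2-en-1-yl]-3-methylpent-2-en-1-ol; 11 2-(diethoxyphosphoryl)propanoic acid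
Product: 12 (2E)-5-[(1S,6R)-1,6-dimethyl-2-(trimethylstannyl)cyclohex-2-en-1-yl]-3-methylpent-2-en-1-yl 2-(diethoxyphosphoryl)propanoate (both epimers at the phosphonate carbon)
Conditions: DCC, DMAP (cat.), CH2Cl2, 0 °C to 23 °C
Reagents that add atoms: none
Why: Carbodiimide (Steglich) esterification attaches to the C15 oxygen the unit that becomes C4, its methyl and C18, which creates the temporary ester tether; the stereocentre at the phosphonate carbon is lost in step 9.

Step 8
Reactants: 13 ethyl (2Z)-3-iodoprop-2-enoate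
Product: 14 (2Z)-3-iodoprop-2-enal
Conditions: i-Bu2AlH, CH2Cl2, −78 °C; aqueous potassium sodium tartrate; used at once
Reagents that add atoms: none
Why: Partial reduction at low temperature stops at the aluminium hemiacetal and should give the Z iodo-enal with retention of geometry, immediate use avoiding Z to E isomerisation.

Step 9
Reactants: 12 (2E)-5-[(1S,6R)-1,6-dimethyl-2-(trimethylstannyl)cyclohex-2-en-1-yl]-3-methylpent-2-en-1-yl 2-(diethoxyphosphoryl)propanoate; 14 (2Z)-3-iodoprop-2-enal
Product: 15 (2E)-5-[(1S,6R)-1,6-dimethyl-2-(trimethylstannyl)cyclohex-2-en-1-yl]-3-methylpent-2-en-1-yl (2E,4Z)-5-iodo-2-methylpenta-2,4-dienoate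
Conditions: NaH, THF, 0 °C; then 14, −78 °C to 0 °C
Reagents that add atoms: none
Why: Horner–Wadsworth–Emmons olefination of the α-methyl phosphonate should give the 2E dienoate (ester trans to the vinyl group) and leave the 4Z iodide and the alkenylstannane intact; this E geometry later encodes the configuration of C4.

Step 10
Reactants: 15 (2E)-5-[(1S,6R)-1,6-dimethyl-2-(trimethylstannyl)cyclohex-2-en-1-yl]-3-methylpent-2-en-1-yl (2E,4Z)-5-iodo-2-methylpenta-2,4-dienoate
Product: 17 bridged lactone diene (15-O to C18 lactone of the (4S,5R,8R,9S,13E)-15-hydroxyhalima-1(10),2,13-trien-18-oic acid), via macrocyclic triene 16 (not isolated)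
Conditions: Cu(O2CC4H3S) (copper thiophene-2-carboxylate, 3 equiv), N-methylpyrrolidone, 0.002 M, 0 °C to 23 °C; then 100 °C
Reagents that add atoms: none
Why: The monovalent copper carboxylate turns the alkenylstannane into an alkenylcopper that couples with the Z iodide with retention and closes the 13-membered lactone 16 through C1–C10 (macrocyclisation by sp2–sp2 coupling, the Stille-type closure used for polyene macrolactones; no palladium is present, so the allylic ester is not ionised). On warming, the triene C5=C10–C1=C2–C3=C4 closes ring A by thermal disrotatory 6π-electrocyclisation, the closest known types being cross-coupling/6π cascades and the previtamin D to pyrocalciferol closure, which also builds a methyl-bearing quaternary carbon. Orbital symmetry places the two outward groups (C6 on C5, C18 on C4) cis and the two inward groups (H5, the C4 methyl) cis, so the E geometry of C3=C4 fixes C4 relative to C5. The sense of rotation relative to C8/C9 is set by the tether: C18 is tied to the chain on the upper face of C9, and the other rotation would need a trans (in,out) 1,3-bridge across ring B inside an 11-membered lactone holding two planar units, so 4S,5R should result. The step needs retention of the Z olefin and ring closure faster than oligomerisation (high dilution); the [1,7]-hydrogen shift from the inward methyl is reversible and returns the same triene geometry.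

Step 11
Reactants: 17 bridged lactone diene
Product: 18 methyl (1S,5S,6R,8aR)-5-[(3E)-5-hydroxy-3-methylpent-3-en-1-yl]-1,5,6-trimethyl-1,5,6,7,8,8a-hexahydronaphthalene-1-carboxylate
Conditions: NaOMe, MeOH, 50 °C
Reagents that add atoms: methanol, CO
Why: Methoxide should open the strained bridged lactone by acyl substitution to give the C18 methyl ester and the free C15 alcohol, and the quaternary C4 cannot epimerise.

Step 12
Reactants: 18 methyl (1S,5S,6R,8aR)-5-[(3E)-5-hydroxy-3-methylpent-3-en-1-yl]-1,5,6-trimethyl-1,5,6,7,8,8a-hexahydronaphthalene-1-carboxylate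
Product: 19 methyl (1S,5S,6R,8aR)-5-[(3E)-5-hydroxy-3-methylpent-3-en-1-yl]-1,5,6-trimethyl-1,2,3,5,6,7,8,8a-octahydronaphthalene-1-carboxylate
Conditions: 2-nitrobenzenesulfonohydrazide, Et3N, CH2Cl2, 23 °C (diimide formed in the flask)
Reagents that add atoms: none
Why: Diimide transfers hydrogen in a concerted syn fashion and discriminates strongly by substitution, so the cis-disubstituted C2=C3 bond should be reduced while the hindered trisubstituted C1=C10 and C13=C14 olefins remain; no stereocentre is created.

Step 13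
Reactants: 19 methyl (1S,5S,6R,8aR)-5-[(3E)-5-hydroxy-3-methylpent-3-en-1-yl]-1,5,6-trimethyl-1,2,3,5,6,7,8,8a-octahydronaphthalene-1-carboxylate
Product: 20 methyl (1S,5S,6R,8aR)-1,5,6-trimethyl-5-[(3E)-3-methyl-5-(propanoyloxy)pent-3-en-1-yl]-1,2,3,5,6,7,8,8a-octahydronaphthalene-1-carboxylate
Conditions: (EtCO)2O, Et3N, DMAP (cat.), CH2Cl2, 0 °C
Reagents that add atoms: propanoic anhydride, CCC(=O)OC(=O)CC
Why: Acylation of the primary allylic alcohol with the anhydride under nucleophilic catalysis gives the propanoate, which is the target.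

Compound list
1 | 2-methylcyclohex-2-en-1-one | CC1=CCCCC1=O | starting material
2 | dimethylaluminium (R)-2,3-dimethylcyclohex-1-en-1-olate | C[C@@H]1CCCC(O[Al](C)C)=C1C | intermediate
3 | (R)-[(2,3-dimethylcyclohex-1-en-1-yl)oxy]trimethylsilane | C[C@@H]1CCCC(O[Si](C)(C)C)=C1C | intermediate
4 | but-3-en-2-one | CC(=O)C=C | starting material
5 | (2S,3R)-2,3-dimethyl-2-(3-oxobutyl)cyclohexan-1-one | CC(=O)CC[C@]1(C)C(=O)CCC[C@H]1C | intermediate
6 | triethyl phosphonoacetate | CCOC(=O)CP(=O)(OCC)OCC | starting material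
7 | ethyl (2E)-5-[(1S,2R)-1,2-dimethyl-6-oxocyclohexyl]-3-methylpent-2-enoate | CCOC(=O)/C=C(\C)CC[C@]1(C)C(=O)CCC[C@H]1C | intermediate
8 | ethyl (2E)-5-[(1S,6R)-1,6-dimethyl-2-(trifluoromethylsulfonyloxy)cyclohex-2-en-1-yl]-3-methylpent-2-enoate | CCOC(=O)/C=C(\C)CC[C@]1(C)C(OS(=O)(=O)C(F)(F)F)=CCC[C@H]1C | intermediate
9 | (5R,6S)-6-[(3E)-5-hydroxy-3-methylpent-3-en-1-yl]-5,6-dimethylcyclohex-1-en-1-yl trifluoromethanesulfonate | OC/C=C(\C)CC[C@]1(C)C(OS(=O)(=O)C(F)(F)F)=CCC[C@H]1C | intermediate
10 | (2E)-5-[(1S,6R)-1,6-dimethyl-2-(trimethylstannyl)cyclohex-2-en-1-yl]-3-methylpent-2-en-1-ol | OC/C=C(\C)CC[C@]1(C)C([Sn](C)(C)C)=CCC[C@H]1C | intermediate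
11 | 2-(diethoxyphosphoryl)propanoic acid | CC(C(=O)O)P(=O)(OCC)OCC | starting material
12 | (2E)-5-[(1S,6R)-1,6-dimethyl-2-(trimethylstannyl)cyclohex-2-en-1-yl]-3-methylpent-2-en-1-yl 2-(diethoxyphosphoryl)propanoate | CCOP(=O)(OCC)C(C)C(=O)OC/C=C(\C)CC[C@]1(C)C([Sn](C)(C)C)=CCC[C@H]1C | intermediate
13 | ethyl (2Z)-3-iodoprop-2-enoate | CCOC(=O)/C=C\I | starting material
14 | (2Z)-3-iodoprop-2-enal | O=C/C=C\I | intermediate
15 | (2E)-5-[(1S,6R)-1,6-dimethyl-2-(trimethylstannyl)cyclohex-2-en-1-yl]-3-methylpent-2-en-1-yl (2E,4Z)-5-iodo-2-methylpenta-2,4-dienoate | I/C=C\C=C(/C)C(=O)OC/C=C(\C)CC[C@]1(C)C([Sn](C)(C)C)=CCC[C@H]1C | intermediate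
16 | 13-membered macrolactone triene (C1–C10 joined; 1Z,3E,13E; 8R,9S) | C1/C=C(\C)CC[C@]2(C)C(=CCC[C@H]2C)/C=C\C=C(/C)C(=O)O1 | intermediate
17 | bridged lactone diene (15-O to C18 lactone; 4S,5R,8R,9S,13E) | O1C/C=C(\C)CC[C@]2(C)C3=CC=C[C@](C)(C1=O)[C@@H]3CC[C@H]2C | intermediate
18 | methyl (1S,5S,6R,8aR)-5-[(3E)-5-hydroxy-3-methylpent-3-en-1-yl]-1,5,6-trimethyl-1,5,6,7,8,8a-hexahydronaphthalene-1-carboxylate | OC/C=C(\C)CC[C@]1(C)C2=CC=C[C@](C)(C(=O)OC)[C@@H]2CC[C@H]1C | intermediate
19 | methyl (1S,5S,6R,8aR)-5-[(3E)-5-hydroxy-3-methylpent-3-en-1-yl]-1,5,6-trimethyl-1,2,3,5,6,7,8,8a-octahydronaphthalene-1-carboxylate | OC/C=C(\C)CC[C@]1(C)C2=CCC[C@](C)(C(=O)OC)[C@@H]2CC[C@H]1C | intermediate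
20 | methyl (1S,5S,6R,8aR)-1,5,6-trimethyl-5-[(3E)-3-methyl-5-(propanoyloxy)pent-3-en-1-yl]-1,2,3,5,6,7,8,8a-octahydronaphthalene-1-carboxylate | CCC(=O)OC/C=C(\C)CC[C@]1(C)C2=CCC[C@](C)(C(=O)OC)[C@@H]2CC[C@H]1C | target

Total step count: 13. Longest linear sequence: 12 steps (steps 1–7 and 9–13; step 8 is the side branch).

Steps most likely to fail

Step 10. Oligomerisation or protodestannylation at the hindered alkenylstannane may outrun closure of the 13-membered ring. The fallback separates the two ring closures and sets out from 10, 11 and 14. Horner–Wadsworth–Emmons reaction of 14 with the dianion of 11 (LiN(SiMe3)2, THF, −78 °C) gives (2E,4Z)-5-iodo-2-methylpenta-2,4-dienoic acid F1. Intermolecular Stille coupling of 10 with F1 (Pd2(dba)3, AsPh3, CuI, DMF, 23 °C) gives the open hydroxy acid triene F2. Yamaguchi macrolactonisation (2,4,6-trichlorobenzoyl chloride, Et3N, DMAP, toluene, high dilution, 23 °C) gives 16, now isolated, and heating in toluene brings about the same tether-controlled electrocyclisation, so the route is rejoined at 17.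

Step 12. Hydrogen transfer may go on to the trisubstituted olefins or stop short. The fallback reduces before the tether is opened and sets out from 17. Hydrogenation with RhCl(PPh3)3 under H2 (benzene, 23 °C), where rhodium binds only the disubstituted olefin and the lactone bridge further shields the others, gives the bridged lactone monoene F3. Methanolysis as in step 11 then gives 19 directly, where the route is rejoined.

Step 11. Acyl substitution at the neopentyl-type lactone carbonyl may be slow, with degradation on forcing. The fallback cleaves the alkyl–oxygen bond instead and sets out from 17. Pd(PPh3)4 with sodium propanoate and propanoic acid in THF ionises the allylic C15–O bond (Tsuji–Trost); the C18 carboxylate leaves and propanoate attacks the primary terminus, giving the propanoyloxy diene acid F4. Me3SiCHN2 in MeOH/toluene gives its methyl ester F5, and diimide reduction as in step 12 gives 20, so the route is rejoined at the target.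

Further compounds
F1 | step 10 | (2E,4Z)-5-iodo-2-methylpenta-2,4-dienoic acid | I/C=C\C=C(/C)C(=O)O
F2 | step 10 | (2E,4Z)-5-[(5R,6S)-6-((3E)-5-hydroxy-3-methylpent-3-en-1-yl)-5,6-dimethylcyclohex-1-en-1-yl]-2-methylpenta-2,4-dienoic acid | OC/C=C(\C)CC[C@]1(C)C(=CCC[C@H]1C)/C=C\C=C(/C)C(=O)O
F3 | step 12 | bridged lactone monoene (15-O to C18 lactone; 4S,5R,8R,9S,13E) | O1C/C=C(\C)CC[C@]2(C)C3=CCC[C@](C)(C1=O)[C@@H]3CC[C@H]2C
F4 | step 11 | (1S,5S,6R,8aR)-1,5,6-trimethyl-5-[(3E)-3-methyl-5-(propanoyloxy)pent-3-en-1-yl]-1,5,6,7,8,8a-hexahydronaphthalene-1-carboxylic acid | CCC(=O)OC/C=C(\C)CC[C@]1(C)C2=CC=C[C@](C)(C(=O)O)[C@@H]2CC[C@H]1C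
F5 | step 11 | methyl (1S,5S,6R,8aR)-1,5,6-trimethyl-5-[(3E)-3-methyl-5-(propanoyloxy)pent-3-en-1-yl]-1,5,6,7,8,8a-hexahydronaphthalene-1-carboxylate | CCC(=O)OC/C=C(\C)CC[C@]1(C)C2=CC=C[C@](C)(C(=O)OC)[C@@H]2CC[C@H]1C
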